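**Plan**

Ring atoms carry carotenoid numbers: C1 is the gem-dimethyl carbon, C2 the CH2, C3 and C4 the carbinol carbons, C5 the methyl-bearing carbon, C6 the chain-bearing carbon. Ring A is the 7,8-didehydro end, ring B the 7',8'-ene end.
Retrosynthesis: the C11=C12 and C11'=C12' double bonds are cut first (two Wittig reactions on a C10 trienedial). The C6–C7 bond of each end group is cut next (Sonogashira for ring A, Stille for ring B), which leads both rings back to one cyclohexenyl triflate. Its parent ketone is opened at the ring bond C4–C5.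
Forward: an (S)-α-silyloxy aldehyde carrying a (Z)-silyl enol ether is closed to the six-membered ring by an intramolecular silyl-transfer Mukaiyama aldol addition. The ring ketone becomes the enol triflate, which is coupled once with an enynol and once with a dienylstannane. The two C15 phosphonium salts are then joined to the C10 dialdehyde one after the other.
Enabling feature: in the 3,4-dihydroxy-2,6,6-trimethylcyclohexene ring, C5 is α and C4 is β to C6, and the quaternary C1 makes C5 the only enolisable position of a C6 ketone. The C6 oxygen therefore serves as a temporary activating group: it makes C5 nucleophilic, passes its silyl group to O4 during ring closure, and later leaves as triflate when C7 is attached.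
Stereochemistry: C3 of both rings comes from (S)-benzyl glycidyl ether. C4 is set in the ring closure by 1,2-induction from C3 in a chair transition state (trans, diequatorial). The E double bonds come from the (E)-enynol, syn-hydrostannation, stereoretentive couplings and E-selective tributylphosphonium ylides.

Key step: step 6

Assumption: the target is the all-E (3S,4S,3'S,4'S) isomer (both rings trans-3,4-diols), and compounds 1, 2, 11 and 21 are taken as commercial materials.

**Route**

Step 1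
Reactants: 1 isobutyric acid; 2 (S)-benzyl glycidyl ether
Product: 4 (S)-5-[(benzyloxy)methyl]-3,3-dimethyldihydrofuran-2(3H)-one, via hydroxy acid 3 (not isolated)
Conditions: LiN(i-Pr)2 (2.2 equiv), THF, 0 → 50 °C; 2, 0 °C → rt; 3 M HCl; TsOH (cat.), PhMe, 60 °C
Reagents that add atoms: none
Why: The dianion of isobutyric acid opens the terminal epoxide at its CH2 carbon (SN2, stereocentre untouched) and the γ-hydroxy acid lactonises on acidification, which installs the quaternary C1 and the (S)-configured C3 oxygen.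

Step 2
Reactants: 4 (S)-5-[(benzyloxy)methyl]-3,3-dimethyldihydrofuran-2(3H)-one
Product: 5 (S)-7-(benzyloxy)-6-hydroxy-4,4-dimethylheptan-3-one (in equilibrium with its cyclic hemiketal)
Conditions: EtLi (1.1 equiv), THF, −78 °C; sat. aq NH4Cl at −78 °C
Reagents that add atoms: ethyllithium, [Li]CC
Why: Mono-addition of an alkyllithium to a lactone should stop at the ketone stage because the lithium hemiketal persists at −78 °C and the tert-alkyl ketone released on quench is hindered.

Step 3
Reactants: 5 (S)-7-(benzyloxy)-6-hydroxy-4,4-dimethylheptan-3-one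
Product: 6 (S,Z)-7-(benzyloxy)-3,6-bis(tert-butyldimethylsilyloxy)-4,4-dimethylhept-2-ene
Conditions: TBSOTf (2.4 equiv), Et3N (4 equiv), CH2Cl2, 0 °C → rt
Reagents that add atoms: tert-butyldimethylsilyl triflate, CC(C)(C)[Si](C)(C)OS(=O)(=O)C(F)(F)F
Why: Silyl triflate/amine silylates the secondary alcohol and soft-enolises the ketone on its only enolisable side, and the (Z)-enol ether is expected because the methyl group avoids allylic strain with the gem-dimethyl carbon.

Step 4
Reactants: 6 (S,Z)-7-(benzyloxy)-3,6-bis(tert-butyldimethylsilyloxy)-4,4-dimethylhept-2-ene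
Product: 7 (S,Z)-2,5-bis(tert-butyldimethylsilyloxy)-4,4-dimethylhept-5-en-1-ol
Conditions: H2 (1 atm), 10% Pd/C, NaHCO3 (solid), EtOAc, rt
Reagents that add atoms: none
Why: Hydrogenolysis of the benzyl ether should spare the trisubstituted silyl enol ether, which is shielded by the neighbouring quaternary carbon and kept from acid by the buffer.

Step 5
Reactants: 7 (S,Z)-2,5-bis(tert-butyldimethylsilyloxy)-4,4-dimethylhept-5-en-1-ol
Product: 8 (S,Z)-2,5-bis(tert-butyldimethylsilyloxy)-4,4-dimethylhept-5-enal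
Conditions: Dess–Martin periodinane (1.3 equiv), pyridine (5 equiv), CH2Cl2, 0 °C → rt
Reagents that add atoms: none
Why: Buffered Dess–Martin oxidation should give the α-silyloxy aldehyde without epimerisation and without loss of the enol ether.

Step 6
Reactants: 8 (S,Z)-2,5-bis(tert-butyldimethylsilyloxy)-4,4-dimethylhept-5-enal
Product: 9 (4S,5S,6S)-4,5-bis(tert-butyldimethylsilyloxy)-2,2,6-trimethylcyclohexan-1-one
Conditions: Tf2NH (5 mol%), CH2Cl2 (0.02 M), −78 → −40 °C; Et3N quench
Reagents that add atoms: none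
Why: Tf2NH protodesilylates a trace of enol ether to TBSNTf2, which silylates the aldehyde oxygen; the enol ether carbon (C5) then attacks the activated aldehyde carbon (C4), and the silyl group on the resulting C6 oxocarbenium is handed to the next aldehyde, so the chain carrier is regenerated and the new alkoxide ends as its TBS ether. The closest known reaction type is the silyl-triflimide-catalysed silyl-transfer Mukaiyama aldol addition, here in its intramolecular form. The cyclohexanone ring closes in the 6-(enolendo)-exo-trig mode. The new carbinol centre C4 is controlled by C3 through a chair transition state in which the C3 silyloxy group is equatorial (an axial one would meet the axial methyl on C1) and the silylated carbonyl oxygen lies antiperiplanar to the enol ether double bond, hence equatorial and trans to O3; the C5 methyl centre follows from the (Z)-enol ether (methyl equatorial) and is erased in step 7. The step needs facial selectivity at the aldehyde and configurational stability at the α-silyloxy carbon: the first rests on the 1,3-diaxial penalty of the alternative chair and the bulk of the silylated oxygen, the second on the absence of base, and the all-equatorial product should also be the thermodynamically preferred isomer.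

Step 7
Reactants: 9 (4S,5S,6S)-4,5-bis(tert-butyldimethylsilyloxy)-2,2,6-trimethylcyclohexan-1-one
Product: 10 (3S,4S)-3,4-bis(tert-butyldimethylsilyloxy)-2,6,6-trimethylcyclohex-1-en-1-yl trifluoromethanesulfonate
Conditions: KN(SiMe3)2 (1.3 equiv), THF, −78 °C; PhNTf2 (1.4 equiv), −78 → 0 °C
Reagents that add atoms: N-phenylbis(trifluoromethanesulfonimide), O=S(=O)(N(c1ccccc1)S(=O)(=O)C(F)(F)F)C(F)(F)F
Why: The ketone has a single α-hydrogen, so enol triflate formation fixes the tetrasubstituted C5=C6 alkene regiospecifically, and the equatorial β-silyloxy group is not aligned for E1cB loss from the enolate.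

Step 8
Reactants: 10 (3S,4S)-3,4-bis(tert-butyldimethylsilyloxy)-2,6,6-trimethylcyclohex-1-en-1-yl trifluoromethanesulfonate; 11 (E)-3-methylpent-2-en-4-yn-1-ol
Product: 12 (E)-5-[(3S,4S)-3,4-bis(tert-butyldimethylsilyloxy)-2,6,6-trimethylcyclohex-1-en-1-yl]-3-methylpent-2-en-4-yn-1-ol
Conditions: 11 (1.3 equiv), Pd(PPh3)4 (5 mol%), CuI (10 mol%), i-Pr2NH, DMF, rt → 45 °C
Reagents that add atoms: none
Why: Sonogashira coupling of hindered 2,6,6-trimethylcyclohexenyl triflates with terminal enynes is well precedented and forms the C6–C7 bond of ring A with the enynol geometry retained.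

Step 9
Reactants: 12 (E)-5-[(3S,4S)-3,4-bis(tert-butyldimethylsilyloxy)-2,6,6-trimethylcyclohex-1-en-1-yl]-3-methylpent-2-en-4-yn-1-ol
Product: 15 tributyl{(E)-5-[(3S,4S)-3,4-bis(tert-butyldimethylsilyloxy)-2,6,6-trimethylcyclohex-1-en-1-yl]-3-methylpent-2-en-4-yn-1-yl}phosphonium bromide, via allylic mesylate 13 (not isolated), via allylic bromide 14 (not isolated)
Conditions: MsCl (1.2 equiv), Et3N (1.5 equiv), THF, −40 °C; LiBr (3 equiv), 0 °C; PBu3 (1.3 equiv), rt
Reagents that add atoms: lithium bromide, [Li+].[Br-]; tributylphosphine, CCCCP(CCCC)CCCC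
Why: Mesylation, bromide displacement and quaternisation of the phosphine run under neutral conditions that spare the allylic silyl ether, and the tributylphosphonium salt is chosen because its ylide gives E-alkenes in the Wittig reaction.

Step 10
Reactants: 11 (E)-3-methylpent-2-en-4-yn-1-ol
Product: 16 (2E,4E)-3-methyl-5-(tributylstannyl)penta-2,4-dien-1-ol
Conditions: Bu3SnH (1.1 equiv), PdCl2(PPh3)2 (2 mol%), THF, 0 °C
Reagents that add atoms: tributyltin hydride, CCCC[SnH](CCCC)CCCC
Why: Pd-catalysed hydrostannation adds Sn–H syn across the terminal alkyne with tin at the distal carbon to give the (E)-vinylstannane, and the minor internal regioisomer should be separable.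

Step 11
Reactants: 10 (3S,4S)-3,4-bis(tert-butyldimethylsilyloxy)-2,6,6-trimethylcyclohex-1-en-1-yl trifluoromethanesulfonate; 16 (2E,4E)-3-methyl-5-(tributylstannyl)penta-2,4-dien-1-ol
Product: 17 (2E,4E)-5-[(3S,4S)-3,4-bis(tert-butyldimethylsilyloxy)-2,6,6-trimethylcyclohex-1-en-1-yl]-3-methylpenta-2,4-dien-1-ol
Conditions: Pd2(dba)3 (2.5 mol%), AsPh3 (20 mol%), LiCl (3 equiv), NMP, 55 °C
Reagents that add atoms: none
Why: Stille coupling of hindered cyclohexenyl triflates with (E)-dienylstannanes under triphenylarsine conditions is precedented in retinoid chemistry and forms the C6–C7 bond of ring B with retention of the stannane geometry.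

Step 12
Reactants: 17 (2E,4E)-5-[(3S,4S)-3,4-bis(tert-butyldimethylsilyloxy)-2,6,6-trimethylcyclohex-1-en-1-yl]-3-methylpenta-2,4-dien-1-ol
Product: 20 tributyl{(2E,4E)-5-[(3S,4S)-3,4-bis(tert-butyldimethylsilyloxy)-2,6,6-trimethylcyclohex-1-en-1-yl]-3-methylpenta-2,4-dien-1-yl}phosphonium bromide, via allylic mesylate 18 (not isolated), via allylic bromide 19 (not isolated)
Conditions: MsCl (1.2 equiv), Et3N (1.5 equiv), THF, −40 °C; LiBr (3 equiv), 0 °C; PBu3 (1.3 equiv), rt
Reagents that add atoms: lithium bromide, [Li+].[Br-]; tributylphosphine, CCCCP(CCCC)CCCC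
Why: The same neutral one-pot sequence as in step 9 should convert the dienol into its Wittig salt by SN2 displacement at the primary allylic carbon.

Step 13
Reactants: 20 tributyl{(2E,4E)-5-[(3S,4S)-3,4-bis(tert-butyldimethylsilyloxy)-2,6,6-trimethylcyclohex-1-en-1-yl]-3-methylpenta-2,4-dien-1-yl}phosphonium bromide; 21 (2E,4E,6E)-2,7-dimethylocta-2,4,6-trienedial
Product: 23 (2E,4E,6E,8E,10E,12E)-13-[(3S,4S)-3,4-bis(tert-butyldimethylsilyloxy)-2,6,6-trimethylcyclohex-1-en-1-yl]-2,7,11-trimethyltrideca-2,4,6,8,10,12-hexaenal, via phosphonium ylide 22 (not isolated)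
Conditions: NaN(SiMe3)2 (1.05 equiv), THF, −78 °C; ylide added to 21 (3 equiv), THF, −78 → 0 °C
Reagents that add atoms: none
Why: Wittig reaction of the allylic tributylphosphonium ylide with an excess of the symmetrical dialdehyde should stop at mono-olefination and form the C11'=C12' bond with E geometry, as semistabilised trialkylphosphonium ylides do.

Step 14
Reactants: 15 tributyl{(E)-5-[(3S,4S)-3,4-bis(tert-butyldimethylsilyloxy)-2,6,6-trimethylcyclohex-1-en-1-yl]-3-methylpent-2-en-4-yn-1-yl}phosphonium bromide; 23 (2E,4E,6E,8E,10E,12E)-13-[(3S,4S)-3,4-bis(tert-butyldimethylsilyloxy)-2,6,6-trimethylcyclohex-1-en-1-yl]-2,7,11-trimethyltrideca-2,4,6,8,10,12-hexaenal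
Product: 25 (3S,4S,3'S,4'S)-3,4,3',4'-tetrakis(tert-butyldimethylsilyloxy)-7,8-didehydro-β,β-carotene (all-E), via phosphonium ylide 24 (not isolated)
Conditions: NaN(SiMe3)2 (1.1 equiv), THF, −78 °C; 23, −78 °C → rt, dark
Reagents that add atoms: none
Why: The second E-selective Wittig reaction forms the C11=C12 bond and completes the C40 chain, and any hindered 11Z isomer should isomerise to E on gentle warming.

Step 15
Reactants: 25 (3S,4S,3'S,4'S)-3,4,3',4'-tetrakis(tert-butyldimethylsilyloxy)-7,8-didehydro-β,β-carotene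
Product: 26 (3S,4S,3'S,4'S)-7,8-didehydro-β,β-carotene-3,4,3',4'-tetrol (all-E)
Conditions: TBAF (8 equiv), THF, 0 °C → rt, dark, argon; aq NH4Cl work-up
Reagents that add atoms: none
Why: Fluoride-mediated desilylation removes the four secondary silyl ethers under non-acidic conditions that the allylic carbinols and the polyene tolerate.

**Compound list**

1 | isobutyric acid | CC(C)C(=O)O | starting material
2 | (S)-benzyl glycidyl ether | C1[C@H](O1)COCc1ccccc1 | starting material
3 | (S)-5-(benzyloxy)-4-hydroxy-2,2-dimethylpentanoic acid | OC(=O)C(C)(C)C[C@H](O)COCc1ccccc1 | intermediate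
4 | (S)-5-[(benzyloxy)methyl]-3,3-dimethyldihydrofuran-2(3H)-one | O=C1O[C@H](COCc2ccccc2)CC1(C)C | intermediate
5 | (S)-7-(benzyloxy)-6-hydroxy-4,4-dimethylheptan-3-one | CCC(=O)C(C)(C)C[C@H](O)COCc1ccccc1 | intermediate
6 | (S,Z)-7-(benzyloxy)-3,6-bis(tert-butyldimethylsilyloxy)-4,4-dimethylhept-2-ene | C/C=C(\O[Si](C)(C)C(C)(C)C)C(C)(C)C[C@H](O[Si](C)(C)C(C)(C)C)COCc1ccccc1 | intermediate
7 | (S,Z)-2,5-bis(tert-butyldimethylsilyloxy)-4,4-dimethylhept-5-en-1-ol | C/C=C(\O[Si](C)(C)C(C)(C)C)C(C)(C)C[C@H](O[Si](C)(C)C(C)(C)C)CO | intermediate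
8 | (S,Z)-2,5-bis(tert-butyldimethylsilyloxy)-4,4-dimethylhept-5-enal | C/C=C(\O[Si](C)(C)C(C)(C)C)C(C)(C)C[C@H](O[Si](C)(C)C(C)(C)C)C=O | intermediate
9 | (4S,5S,6S)-4,5-bis(tert-butyldimethylsilyloxy)-2,2,6-trimethylcyclohexan-1-one | O=C1[C@@H](C)[C@H](O[Si](C)(C)C(C)(C)C)[C@@H](O[Si](C)(C)C(C)(C)C)CC1(C)C | intermediate
10 | (3S,4S)-3,4-bis(tert-butyldimethylsilyloxy)-2,6,6-trimethylcyclohex-1-en-1-yl trifluoromethanesulfonate | CC1=C(OS(=O)(=O)C(F)(F)F)C(C)(C)C[C@H](O[Si](C)(C)C(C)(C)C)[C@H]1O[Si](C)(C)C(C)(C)C | intermediate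
11 | (E)-3-methylpent-2-en-4-yn-1-ol | C#C/C(C)=C/CO | starting material
12 | (E)-5-[(3S,4S)-3,4-bis(tert-butyldimethylsilyloxy)-2,6,6-trimethylcyclohex-1-en-1-yl]-3-methylpent-2-en-4-yn-1-ol | CC1=C(C#C/C(C)=C/CO)C(C)(C)C[C@H](O[Si](C)(C)C(C)(C)C)[C@H]1O[Si](C)(C)C(C)(C)C | intermediate
13 | methanesulfonate of 12 | CC1=C(C#C/C(C)=C/COS(C)(=O)=O)C(C)(C)C[C@H](O[Si](C)(C)C(C)(C)C)[C@H]1O[Si](C)(C)C(C)(C)C | intermediate
14 | allylic bromide from 12 | CC1=C(C#C/C(C)=C/CBr)C(C)(C)C[C@H](O[Si](C)(C)C(C)(C)C)[C@H]1O[Si](C)(C)C(C)(C)C | intermediate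
15 | tributyl{(E)-5-[(3S,4S)-3,4-bis(tert-butyldimethylsilyloxy)-2,6,6-trimethylcyclohex-1-en-1-yl]-3-methylpent-2-en-4-yn-1-yl}phosphonium bromide | CC1=C(C#C/C(C)=C/C[P+](CCCC)(CCCC)CCCC)C(C)(C)C[C@H](O[Si](C)(C)C(C)(C)C)[C@H]1O[Si](C)(C)C(C)(C)C.[Br-] | intermediate
16 | (2E,4E)-3-methyl-5-(tributylstannyl)penta-2,4-dien-1-ol | CCCC[Sn](CCCC)(CCCC)/C=C/C(C)=C/CO | intermediate
17 | (2E,4E)-5-[(3S,4S)-3,4-bis(tert-butyldimethylsilyloxy)-2,6,6-trimethylcyclohex-1-en-1-yl]-3-methylpenta-2,4-dien-1-ol | CC1=C(/C=C/C(C)=C/CO)C(C)(C)C[C@H](O[Si](C)(C)C(C)(C)C)[C@H]1O[Si](C)(C)C(C)(C)C | intermediate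
18 | methanesulfonate of 17 | CC1=C(/C=C/C(C)=C/COS(C)(=O)=O)C(C)(C)C[C@H](O[Si](C)(C)C(C)(C)C)[C@H]1O[Si](C)(C)C(C)(C)C | intermediate
19 | allylic bromide from 17 | CC1=C(/C=C/C(C)=C/CBr)C(C)(C)C[C@H](O[Si](C)(C)C(C)(C)C)[C@H]1O[Si](C)(C)C(C)(C)C | intermediate
20 | tributyl{(2E,4E)-5-[(3S,4S)-3,4-bis(tert-butyldimethylsilyloxy)-2,6,6-trimethylcyclohex-1-en-1-yl]-3-methylpenta-2,4-dien-1-yl}phosphonium bromide | CC1=C(/C=C/C(C)=C/C[P+](CCCC)(CCCC)CCCC)C(C)(C)C[C@H](O[Si](C)(C)C(C)(C)C)[C@H]1O[Si](C)(C)C(C)(C)C.[Br-] | intermediate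
21 | (2E,4E,6E)-2,7-dimethylocta-2,4,6-trienedial | O=C/C(C)=C/C=C/C=C(C)/C=O | starting material
22 | ylide of 20 | CC1=C(/C=C/C(C)=C/[CH-][P+](CCCC)(CCCC)CCCC)C(C)(C)C[C@H](O[Si](C)(C)C(C)(C)C)[C@H]1O[Si](C)(C)C(C)(C)C | intermediate
23 | (2E,4E,6E,8E,10E,12E)-13-[(3S,4S)-3,4-bis(tert-butyldimethylsilyloxy)-2,6,6-trimethylcyclohex-1-en-1-yl]-2,7,11-trimethyltrideca-2,4,6,8,10,12-hexaenal | CC1=C(/C=C/C(C)=C/C=C/C(C)=C/C=C/C=C(C)/C=O)C(C)(C)C[C@H](O[Si](C)(C)C(C)(C)C)[C@H]1O[Si](C)(C)C(C)(C)C | intermediate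
24 | ylide of 15 | CC1=C(C#C/C(C)=C/[CH-][P+](CCCC)(CCCC)CCCC)C(C)(C)C[C@H](O[Si](C)(C)C(C)(C)C)[C@H]1O[Si](C)(C)C(C)(C)C | intermediate
25 | (3S,4S,3'S,4'S)-3,4,3',4'-tetrakis(tert-butyldimethylsilyloxy)-7,8-didehydro-β,β-carotene (all-E) | CC1=C(C#C/C(C)=C/C=C/C(C)=C/C=C/C=C(C)/C=C/C=C(C)/C=C/C2=C(C)[C@H](O[Si](C)(C)C(C)(C)C)[C@@H](O[Si](C)(C)C(C)(C)C)CC2(C)C)C(C)(C)C[C@H](O[Si](C)(C)C(C)(C)C)[C@H]1O[Si](C)(C)C(C)(C)C | intermediate
26 | (3S,4S,3'S,4'S)-7,8-didehydro-β,β-carotene-3,4,3',4'-tetrol (all-E) | CC1=C(C#C/C(C)=C/C=C/C(C)=C/C=C/C=C(C)/C=C/C=C(C)/C=C/C2=C(C)[C@H](O)[C@@H](O)CC2(C)C)C(C)(C)C[C@H](O)[C@H]1O | target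

**Step count**

Total steps: 15. Longest linear sequence: 12 (steps 1–7, 11, 12, 13, 14, 15).

**Steps most likely to fail**

Step 6. The risk is poor facial selectivity at the aldehyde carbon (the carbinol would then form cis to O3) or stalling of the silyl transfer. The fallback sets the carbinol configuration by an epoxidation instead of by the aldol face.
- It sets out from 8: stoichiometric BF3·OEt2 in CH2Cl2 at −78 °C closes the same bond and gives the free β-hydroxy ketone (4S)-4-(tert-butyldimethylsilyloxy)-5-hydroxy-2,2,6-trimethylcyclohexan-1-one F1, whatever its carbinol configuration.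
- MsCl/Et3N converts it into the mesylate of this β-hydroxy ketone F2, which DBU eliminates to (S)-4-(tert-butyldimethylsilyloxy)-2,6,6-trimethylcyclohex-2-en-1-one F3.
- Weitz–Scheffer epoxidation (H2O2, NaOH, MeOH) should add anti to the allylic silyloxy group and give 5-(tert-butyldimethylsilyloxy)-1,3,3-trimethyl-7-oxabicyclo[4.1.0]heptan-2-one (epoxide trans to the silyloxy group) F4.
- SmI2 in THF/MeOH at −78 °C opens the epoxide at the α-carbon and leaves (4S,5S)-4-(tert-butyldimethylsilyloxy)-5-hydroxy-2,2,6-trimethylcyclohexan-1-one F5.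
- TBSOTf/2,6-lutidine then comes back to the route at 9; either configuration at the methyl-bearing carbon serves, since step 7 removes it.

Step 11. The risk is slow oxidative addition and transmetalation at the hindered tetrasubstituted triflate, with protodestannylation or homocoupling of the stannane taking over. The fallback builds the ring B side chain by olefination instead of cross-coupling.
- It sets out from 10: Pd-catalysed formylation (Pd(OAc)2, dppp, CO, Et3SiH, Et3N, DMF, 70 °C) gives (3S,4S)-3,4-bis(tert-butyldimethylsilyloxy)-2,6,6-trimethylcyclohex-1-ene-1-carbaldehyde F6.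
- Horner–Wadsworth–Emmons reaction with triethyl 3-methyl-4-phosphonocrotonate (NaH, THF) gives ethyl (2E,4E)-5-[(3S,4S)-3,4-bis(tert-butyldimethylsilyloxy)-2,6,6-trimethylcyclohex-1-en-1-yl]-3-methylpenta-2,4-dienoate F7.
- i-Bu2AlH at −78 °C reduces the ester and comes back to the route at 17.

Step 4. The risk is saturation or hydrolysis of the silyl enol ether during hydrogenolysis, which would remove the nucleophile needed in step 6. The fallback removes the benzyl group before the enol ether is made.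
- It sets out from 5: TBSCl/imidazole gives (S)-7-(benzyloxy)-6-(tert-butyldimethylsilyloxy)-4,4-dimethylheptan-3-one F8.
- Hydrogenolysis (H2, Pd/C, EtOAc) at this ketone stage gives (S)-6-(tert-butyldimethylsilyloxy)-7-hydroxy-4,4-dimethylheptan-3-one F9.
- Ac2O/pyridine gives (S)-2-(tert-butyldimethylsilyloxy)-4,4-dimethyl-5-oxoheptyl acetate F10.
- TBSOTf/Et3N gives (S,Z)-2,5-bis(tert-butyldimethylsilyloxy)-4,4-dimethylhept-5-en-1-yl acetate F11.
- i-Bu2AlH at −78 °C removes the acetate and comes back to the route at 7.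

Further compounds
F1 | step 6 | (4S)-4-(tert-butyldimethylsilyloxy)-5-hydroxy-2,2,6-trimethylcyclohexan-1-one (carbinol and methyl centres undefined) | O=C1C(C)C(O)[C@@H](O[Si](C)(C)C(C)(C)C)CC1(C)C
F2 | step 6 | mesylate of the β-hydroxy ketone F1 | O=C1C(C)C(OS(C)(=O)=O)[C@@H](O[Si](C)(C)C(C)(C)C)CC1(C)C
F3 | step 6 | (S)-4-(tert-butyldimethylsilyloxy)-2,6,6-trimethylcyclohex-2-en-1-one | CC1=C[C@@H](O[Si](C)(C)C(C)(C)C)CC(C)(C)C1=O
F4 | step 6 | 5-(tert-butyldimethylsilyloxy)-1,3,3-trimethyl-7-oxabicyclo[4.1.0]heptan-2-one (epoxide trans to the silyloxy group) | O=C1C(C)(C)C[C@H](O[Si](C)(C)C(C)(C)C)[C@H]2O[C@@]12C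
F5 | step 6 | (4S,5S)-4-(tert-butyldimethylsilyloxy)-5-hydroxy-2,2,6-trimethylcyclohexan-1-one | O=C1C(C)(C)C[C@H](O[Si](C)(C)C(C)(C)C)[C@@H](O)C1C
F6 | step 11 | (3S,4S)-3,4-bis(tert-butyldimethylsilyloxy)-2,6,6-trimethylcyclohex-1-ene-1-carbaldehyde | CC1=C(C=O)C(C)(C)C[C@H](O[Si](C)(C)C(C)(C)C)[C@H]1O[Si](C)(C)C(C)(C)C
F7 | step 11 | ethyl (2E,4E)-5-[(3S,4S)-3,4-bis(tert-butyldimethylsilyloxy)-2,6,6-trimethylcyclohex-1-en-1-yl]-3-methylpenta-2,4-dienoate | CC1=C(/C=C/C(C)=C/C(=O)OCC)C(C)(C)C[C@H](O[Si](C)(C)C(C)(C)C)[C@H]1O[Si](C)(C)C(C)(C)C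
F8 | step 4 | (S)-7-(benzyloxy)-6-(tert-butyldimethylsilyloxy)-4,4-dimethylheptan-3-one | CCC(=O)C(C)(C)C[C@H](O[Si](C)(C)C(C)(C)C)COCc1ccccc1
F9 | step 4 | (S)-6-(tert-butyldimethylsilyloxy)-7-hydroxy-4,4-dimethylheptan-3-one | CCC(=O)C(C)(C)C[C@H](O[Si](C)(C)C(C)(C)C)CO
F10 | step 4 | (S)-2-(tert-butyldimethylsilyloxy)-4,4-dimethyl-5-oxoheptyl acetate | CCC(=O)C(C)(C)C[C@H](O[Si](C)(C)C(C)(C)C)COC(C)=O
F11 | step 4 | (S,Z)-2,5-bis(tert-butyldimethylsilyloxy)-4,4-dimethylhept-5-en-1-yl acetate | C/C=C(\O[Si](C)(C)C(C)(C)C)C(C)(C)C[C@H](O[Si](C)(C)C(C)(C)C)COC(C)=O
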